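Daucane numbering: C1 methyl-bearing ring-fusion carbon, C4 isopropyl carbinol, C5 ring-fusion CH, C6 anisoate carbon, C8=C9 olefin, C10 angelate carbon. The cycloheptene (C1, C5–C10) is grown from the cyclohexene of a cis-decalin by a semipinacol 1,2-shift: in a mesylate whose ring-fusion carbinol C6 flanks the C5 leaving group, C1 migrates from C6 to C5. This one operation inserts C5 into the six-membered ring C1/C10/C9/C8/C7/C6, contracts the other ring to the cyclopentane, unmasks the C6 ketone and sets C5 (trans fusion). The decalin comes from a proline Robinson annulation. The step exploits the C6(O)–C5(H)–C1(quaternary) triad.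

Key step: step 10

Remark: the target atom numbers are kept for all decalin intermediates (ring fusion C1–C6; C10 next to C1; C4 next to C5); β is the face of the C1 methyl, α the opposite face.
Remark: the decalins made before step 5 are carried as mixtures of C8 epimers, because C8 becomes trigonal in step 5; L-proline is assumed to give the (S)-configured annulation product as it does for the Wieland–Miescher ketone, with an enantiomeric upgrade by crystallisation of an intermediate if needed.

Step 1
Reactants: 1 5-methylcyclohexane-1,3-dione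
Product: 2 2,5-dimethylcyclohexane-1,3-dione
Conditions: MeI, NaOH, H2O–MeOH, 65 °C
Reagents that add atoms: iodomethane, CI
Why: C-alkylation of the 1,3-dione enolate at the carbon between the carbonyls (enolate alkylation) is the standard entry to 2-methyl-1,3-diones and sets no stereocentre of consequence.

Step 2
Reactants: 2 2,5-dimethylcyclohexane-1,3-dione; 3 methyl vinyl ketone
Product: 6 (8aS)-3,8a-dimethyl-3,4,8,8a-tetrahydronaphthalene-1,6(2H,7H)-dione, via triketone 4 (not isolated), via aldol ketol 5 (not isolated)
Conditions: L-proline (0.35 equiv), DMSO, 35 °C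
Reagents that add atoms: none
Why: Proline-catalysed Robinson annulation (Hajos–Parrish–Eder–Sauer–Wiechert reaction), in which Michael addition gives the triketone, the enamine aldol through the acid-directed transition state differentiates the two ring carbonyls and should set (S) at C1 as for the Wieland–Miescher ketone, and dehydration gives the C4 enone with the C10 ketone left free.

Step 3
Reactants: 6 (8aS)-3,8a-dimethyl-3,4,8,8a-tetrahydronaphthalene-1,6(2H,7H)-dione
Product: 7 (4aS,5S)-5-hydroxy-4a,7-dimethyl-4,4a,5,6,7,8-hexahydronaphthalen-2(3H)-one (10β-alcohol)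
Conditions: NaBH4 (0.3 equiv), EtOH, −10 °C
Reagents that add atoms: none
Why: Chemoselective borohydride reduction of the saturated C10 ketone in the presence of the enone, with hydride entering anti to the axial C1 methyl to give the 10β-alcohol, which only masks C10 during the organometallic addition of step 4.

Step 4
Reactants: 7 10β-hydroxy enone
Product: 8 decalin diol with 10β-OH, 4β-OH, 4α-isopropyl and the C5=C6 olefin
Conditions: i-PrMgCl, CeCl3, THF, −78 to 0 °C
Reagents that add atoms: isopropylmagnesium chloride, CC(C)[Mg]Cl
Why: Organocerium 1,2-addition to the enone suppresses enolisation and conjugate addition, and the nucleophile should enter axially from the α-face, anti to the C1 methyl as in additions to steroidal 4-en-3-ones, which sets C4 with the hydroxyl β and the isopropyl group α.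

Step 5
Reactants: 8 decalin diol
Product: 10 dienone 6-hydroxy-3,8a-dimethyl-6-(propan-2-yl)-6,7,8,8a-tetrahydronaphthalen-1(4H)-one, via ketone 9 (not isolated)
Conditions: IBX, 4-methoxypyridine N-oxide, DMSO, 25 °C
Reagents that add atoms: none
Why: IBX oxidation of the C10 carbinol followed by IBX-mediated α,β-dehydrogenation of the ketone, which is enolisable only toward C9, should give the C8=C9 enone and make C8 trigonal so that both epimers converge; the skipped dienone is used directly.

Step 6
Reactants: 10 dienone
Product: 12 triol enone with 4β-, 5β- and 6β-OH (cis-decalin), via osmate ester 11 (not isolated)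
Conditions: OsO4, TMEDA, CH2Cl2, −78 °C; then HCl, MeOH, 25 °C
Reagents that add atoms: osmium tetroxide, O=[Os](=O)(=O)=O
Why: Hydrogen-bond-directed dihydroxylation, in which the OsO4·TMEDA complex is bound by the allylic C4 hydroxyl and should add to the C5=C6 olefin from the same β-face (as hydroxyl-directed reagents do with steroidal 4-en-3β-ols), setting the C5 and C6 hydroxyls cis to the C4 hydroxyl and the C1 methyl while the electron-poor enone olefin is left untouched.

Step 7
Reactants: 12 triol enone
Product: 13 tetraol with 10α-OH and 4β-, 5β-, 6β-OH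
Conditions: Me4NBH(OAc)3, MeCN–AcOH, −30 °C
Reagents that add atoms: none
Why: Evans–Saksena reduction, in which the ring-fusion C6 hydroxyl (1,3 to the carbonyl, β-face) exchanges onto boron and delivers hydride intramolecularly to the β-face of C10, giving the 1,3-anti diol, that is the 10α-alcohol trans to the C1 methyl that external hydride (which attacks anti to the methyl) would not give.

Step 8
Reactants: 13 tetraol; 14 angelic acid
Product: 16 C10 angelate of the tetraol, via mixed anhydride 15 (not isolated)
Conditions: 2,4,6-trichlorobenzoyl chloride, Et3N, toluene, 25 °C; then 13, 70 °C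
Reagents that add atoms: none
Why: Yamaguchi esterification run without DMAP to avoid angelate-to-tiglate isomerisation, which should acylate the allylic C10 hydroxyl selectively because the other secondary hydroxyl (C5) is flanked by two fully substituted carbinol carbons and the remaining hydroxyls are tertiary.

Step 9
Reactants: 16 C10 angelate triol
Product: 17 C5 mesylate with free C4 and C6 hydroxyls
Conditions: MsCl, Et3N, CH2Cl2, −20 °C
Reagents that add atoms: methanesulfonyl chloride, CS(=O)(=O)Cl
Why: Sulfonylation through the sulfene of the only secondary hydroxyl left, which places the leaving group β, cis to the C6 hydroxyl and to the C1 methyl, without touching a stereocentre.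

Step 10
Reactants: 17 C5 mesylate
Product: 18 trans-fused hydroazulenone, 4β-hydroxy-6-oxodauc-8-en-10α-yl angelate
Conditions: AlEt3, CH2Cl2, −78 to 0 °C
Reagents that add atoms: none
Why: Semipinacol rearrangement of a 2-mesyloxy tertiary alcohol, the classical decalin-to-hydroazulene reorganisation: AlEt3 turns the C6 hydroxyl into an aluminium alkoxide and activates the mesylate, and the C1–C6 bond, antiperiplanar to the equatorial C5–O bond, shifts to C5 as C6 becomes the ketone. The cyclopentane is closed by this suprafacial 1,2-alkyl shift (ring contraction, new C1–C5 bond), and the cycloheptene arises from the cyclohexene by one-carbon expansion through insertion of C5. C5 is the only new stereocentre and is set by inversion at the mesylate carbon with retention at the migrating C1, so the β-mesylate (cis to the C1 methyl) gives 5α-H and the trans ring fusion. The reactive chair, with the mesylate and the isopropyl group equatorial, should be the preferred conformer of the cis-decalin. The step needs migration of C1 rather than of C3 driven by the C4 alkoxide, which the higher migratory aptitude of the fully substituted C1 over a methylene should secure, while the cis arrangement of all three oxygens excludes epoxide formation.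

Step 11
Reactants: 18 hydroazulenone
Product: 19 4β,6α-dihydroxydauc-8-en-10α-yl angelate
Conditions: Me4NBH(OAc)3, MeCN–AcOH, −30 °C
Reagents that add atoms: none
Why: Evans–Saksena reduction directed by the tertiary C4 β-hydroxyl, which lies 1,3 to the C6 ketone on its β-face, so that hydride is delivered to the β-face and the 4β,6α (1,3-anti) diol should result, the cold, mildly acidic medium leaving the β,γ-olefin and C5 untouched.

Step 12
Reactants: 19 diol angelate; 20 4-methoxybenzoyl chloride
Product: 21 target, 10α-angeloyloxy-4β-hydroxydauc-8-en-6α-yl 4-methoxybenzoate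
Conditions: pyridine, DMAP (cat.), CH2Cl2, 0 to 25 °C
Reagents that add atoms: none
Why: Acylation under nucleophilic catalysis of the only secondary hydroxyl, the tertiary C4 hydroxyl being unreactive and the angelate not isomerising at room temperature, so no stereocentre is touched.

Compound list
1 | 5-methylcyclohexane-1,3-dione | CC1CC(=O)CC(=O)C1 | starting material
2 | 2,5-dimethylcyclohexane-1,3-dione | CC1CC(=O)C(C)C(=O)C1 | intermediate
3 | methyl vinyl ketone (but-3-en-2-one) | CC(=O)C=C | starting material
4 | 2,5-dimethyl-2-(3-oxobutyl)cyclohexane-1,3-dione (cis/trans mixture) | CC(=O)CCC1(C)C(=O)CC(C)CC1=O | intermediate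
5 | aldol ketol, (8aS)-4a-hydroxy-3,8a-dimethyloctahydronaphthalene-1,6-dione, 4a-OH cis to the 8a-methyl (C8 epimers) | C[C@@]12C(=O)CC(C)C[C@]1(O)CC(=O)CC2 | intermediate
6 | (8aS)-3,8a-dimethyl-3,4,8,8a-tetrahydronaphthalene-1,6(2H,7H)-dione (C10 ketone, C4 enone; C8 epimers) | C[C@@]12C(=O)CC(C)CC1=CC(=O)CC2 | intermediate
7 | (4aS,5S)-5-hydroxy-4a,7-dimethyl-4,4a,5,6,7,8-hexahydronaphthalen-2(3H)-one (10β-OH cis to the C1 methyl; C8 epimers) | C[C@@]12[C@@H](O)CC(C)CC1=CC(=O)CC2 | intermediate
8 | decalin diol, 4a,7-dimethyl-2-(propan-2-yl)-2,3,4,4a,5,6,7,8-octahydronaphthalene-2,5-diol: 10β-OH and 4β-OH cis to the C1 methyl, 4α-isopropyl, C5=C6 olefin (C8 epimers) | C[C@@]12[C@@H](O)CC(C)CC1=C[C@](O)(C(C)C)CC2 | intermediate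
9 | C10 ketone of 8, 6-hydroxy-3,8a-dimethyl-6-(propan-2-yl)-3,4,6,7,8,8a-hexahydronaphthalen-1(2H)-one (C8 epimers) | C[C@@]12C(=O)CC(C)CC1=C[C@](O)(C(C)C)CC2 | intermediate
10 | dienone, 6-hydroxy-3,8a-dimethyl-6-(propan-2-yl)-6,7,8,8a-tetrahydronaphthalen-1(4H)-one: C10 ketone, C8=C9 and C5=C6 olefins, 4β-OH, 4α-isopropyl | C[C@@]12C(=O)C=C(C)CC1=C[C@](O)(C(C)C)CC2 | intermediate
11 | TMEDA-chelated osmate ester (hexavalent osmium) of triol 12 through the β-oxygens on C5 and C6 | C[C@@]12C(=O)C=C(C)C[C@]1(O[Os]3(=O)=O)[C@@H](O3)[C@](O)(C(C)C)CC2.CN(C)CCN(C)C | intermediate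
12 | triol enone, 4a,5,6-trihydroxy-3,8a-dimethyl-6-(propan-2-yl)-4a,5,6,7,8,8a-hexahydronaphthalen-1(4H)-one: 4β-, 5β-, 6β-OH all cis to the C1 methyl (cis-decalin), 4α-isopropyl | C[C@@]12C(=O)C=C(C)C[C@]1(O)[C@@H](O)[C@](O)(C(C)C)CC2 | intermediate
13 | tetraol, as 12 with the C10 ketone reduced to the 10α-alcohol (trans to the C1 methyl) | C[C@@]12[C@H](O)C=C(C)C[C@]1(O)[C@@H](O)[C@](O)(C(C)C)CC2 | intermediate
14 | angelic acid, (Z)-2-methylbut-2-enoic acid | C/C=C(/C)C(=O)O | starting material
15 | (Z)-2-methylbut-2-enoic 2,4,6-trichlorobenzoic anhydride | C/C=C(/C)C(=O)OC(=O)c1c(Cl)cc(Cl)cc1Cl | intermediate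
16 | C10 α-angelate of tetraol 13 (4β-, 5β-, 6β-OH free) | C[C@@]12[C@H](OC(=O)/C(C)=C\C)C=C(C)C[C@]1(O)[C@@H](O)[C@](O)(C(C)C)CC2 | intermediate
17 | C5 β-mesylate of 16 (4β- and 6β-OH free, 10α-angelate) | C[C@@]12[C@H](OC(=O)/C(C)=C\C)C=C(C)C[C@]1(O)[C@@H](OS(C)(=O)=O)[C@](O)(C(C)C)CC2 | intermediate
18 | 4β-hydroxy-6-oxodauc-8-en-10α-yl angelate (trans-fused: 1β-methyl, 5α-H; 4α-isopropyl) | C/C=C(/C)C(=O)O[C@@H]1C=C(C)CC(=O)[C@@H]2[C@]1(C)CC[C@@]2(O)C(C)C | intermediate
19 | 4β,6α-dihydroxydauc-8-en-10α-yl angelate | C/C=C(/C)C(=O)O[C@@H]1C=C(C)C[C@H](O)[C@@H]2[C@]1(C)CC[C@@]2(O)C(C)C | intermediate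
20 | 4-methoxybenzoyl chloride | COc1ccc(cc1)C(Cl)=O | starting material
21 | (3R,3aS,4S,8R,8aS)-3-hydroxy-6,8a-dimethyl-8-{[(2Z)-2-methylbut-2-enoyl]oxy}-3-(propan-2-yl)-1,2,3,3a,4,5,8,8a-octahydroazulen-4-yl 4-methoxybenzoate | C/C=C(/C)C(=O)O[C@@H]1C=C(C)C[C@H](OC(=O)c2ccc(OC)cc2)[C@@H]2[C@]1(C)CC[C@@]2(O)C(C)C | target

Total step count: 12. Longest linear sequence: 12 steps (from 1 to 21); 3, 14 and 20 are commercial.

Steps most likely to fail

Step 10. What may go wrong: the C4 alkoxide competes as the pushing group, so that C3 instead of C1 migrates to C5 and the carbinol ring contracts to an isobutyryl hydrindane. Fallback: the C4 hydroxyl is masked before the shift, with the osmate ester serving as a temporary protecting group for the C5/C6 diol. It sets out from 11, isolated as the stable TMEDA chelate, in which the C4 hydroxyl is the only free OH. TESOTf, 2,6-lutidine, CH2Cl2 should give the C4 triethylsilyl ether of the osmate ester F1, and aqueous Na2SO3, THF should release the C4-silylated diol enone F2. The main sequence is then repeated on the silyl ether: Me4NBH(OAc)3 should give the 10α-alcohol F3, Yamaguchi acylation with 14 the C10 angelate F4, and MsCl, Et3N the C5 mesylate F5. AlEt3 then lets only the C6 oxygen push and should give the C4 silyl ether of the hydroazulenone F6. HF·pyridine, THF removes the silyl group and the route is rejoined at 18.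

Step 6. What may go wrong: poor facial selectivity, with osmylation anti to the axial C1 methyl (α-face) leading to the trans-decalin diol because the directing hydroxyl is tertiary and hindered. Fallback: the order of oxidation and osmylation is reversed, so that the olefin is flanked by two β-hydroxyls and no second olefin is present. It sets out from 8. OsO4, TMEDA, CH2Cl2, −78 °C is then directed by both the allylic C4 and the homoallylic C10 hydroxyl and should give the osmate ester of the diol F7, which is kept as diol protection. IBX, 4-methoxypyridine N-oxide, DMSO oxidises the C10 carbinol to the ketone osmate ester F8 (not isolated) and dehydrogenates it. The route is rejoined at 11, which is cleaved as in step 6.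

Step 5. What may go wrong: migration of the C5=C6 double bond into conjugation with the new enone through the doubly allylic C7 methylene, or allylic transposition of the tertiary C4 alcohol under the hypervalent-iodine conditions. Fallback: a stepwise enolate route in which base is used only before the enone exists. It sets out from 8. Dess–Martin periodinane, CH2Cl2 gives ketone 9, now isolated. LiN(i-Pr)2 (2.2 equiv), THF, −78 °C, then PhSeBr should give the C9 phenylselenide F9, whose C9 centre can epimerise so that either C8 epimer reaches a syn arrangement. H2O2, pyridine, CH2Cl2, 0 °C effects selenoxide syn-elimination toward C8 and the route is rejoined at 10.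

Further compounds
F1 | step 10 | C4 triethylsilyl ether of osmate ester 11 (TMEDA chelate, hexavalent osmium) | C[C@@]12C(=O)C=C(C)C[C@]1(O[Os]3(=O)=O)[C@@H](O3)[C@](O[Si](CC)(CC)CC)(C(C)C)CC2.CN(C)CCN(C)C
F2 | step 10 | 5β,6β-diol enone with C4 triethylsilyl ether | C[C@@]12C(=O)C=C(C)C[C@]1(O)[C@@H](O)[C@](O[Si](CC)(CC)CC)(C(C)C)CC2
F3 | step 10 | 10α-alcohol of F2 | C[C@@]12[C@H](O)C=C(C)C[C@]1(O)[C@@H](O)[C@](O[Si](CC)(CC)CC)(C(C)C)CC2
F4 | step 10 | C10 angelate of F3 | C[C@@]12[C@H](OC(=O)/C(C)=C\C)C=C(C)C[C@]1(O)[C@@H](O)[C@](O[Si](CC)(CC)CC)(C(C)C)CC2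
F5 | step 10 | C5 mesylate of F4 | C[C@@]12[C@H](OC(=O)/C(C)=C\C)C=C(C)C[C@]1(O)[C@@H](OS(C)(=O)=O)[C@](O[Si](CC)(CC)CC)(C(C)C)CC2
F6 | step 10 | C4 triethylsilyl ether of hydroazulenone 18 | C/C=C(/C)C(=O)O[C@@H]1C=C(C)CC(=O)[C@@H]2[C@]1(C)CC[C@@]2(O[Si](CC)(CC)CC)C(C)C
F7 | step 6 | TMEDA-chelated osmate ester of diol 8 through the C5 and C6 oxygens (10β-OH and 4β-OH free) | C[C@@]12[C@@H](O)CC(C)C[C@]1(O[Os]3(=O)=O)[C@@H](O3)[C@](O)(C(C)C)CC2.CN(C)CCN(C)C
F8 | step 6 | C10 ketone of osmate ester F7 | C[C@@]12C(=O)CC(C)C[C@]1(O[Os]3(=O)=O)[C@@H](O3)[C@](O)(C(C)C)CC2.CN(C)CCN(C)C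
F9 | step 5 | C9 phenylselenide of ketone 9 | C[C@@]12C(=O)C([Se]c3ccccc3)C(C)CC1=C[C@](O)(C(C)C)CC2
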